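**Assumption:** the target SMILES contains no stereocentres and no stereo-defined double bond (stevensine is achiral; the C4=C5 olefin is cis by ring constraint), so "single enantiomer" is taken to mean the constitution exactly as drawn.

## Retrosynthetic overview

1. Stevensine (7) ⇒ its acyclic alkyne isomer "9,10-didehydro-oroidin" (6), by an acid-mediated 7-endo-dig cycloisomerisation that forms the C3a–C4 bond and the C4=C5 olefin in one redox-neutral step. This replaces the usual azepinone-first, aminoimidazole-addition, late-oxidation sequence.
2. 6 ⇒ amide bond between 4,5-dibromo-2-(trichloroacetyl)pyrrole (5) and aminopropynyl-2-aminoimidazole (4).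
3. 4 ⇒ one-pot double hydrazinolysis of 3, where phthalimide masks the amine and imidazo[1,2-a]pyrimidine masks the 2-aminoimidazole.
4. 3 ⇒ Sonogashira coupling of 3-bromoimidazo[1,2-a]pyrimidine (1) with N-propargylphthalimide (2).
5. Ring order: the pyrrole and (masked) imidazole are purchased; the seven-membered lactam is the only ring formed, and it is formed last.

## Route

**Step 1**
Reactants: 1, 3-bromoimidazo[1,2-a]pyrimidine; 2, N-propargylphthalimide (2-(prop-2-yn-1-yl)isoindoline-1,3-dione)
Product: 3, 2-[3-(imidazo[1,2-a]pyrimidin-3-yl)prop-2-yn-1-yl]isoindoline-1,3-dione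
Conditions: PdCl2(PPh3)2 (5 mol %), CuI (10 mol %), Et3N, DMF, 70 °C, Ar; aq. NH3/EDTA wash to strip Cu
Reagents that add atoms: none (both coupling partners are listed reactants)
Why: Sonogashira coupling at the C3–Br bond of the N-fused heteroaryl bromide; the bicycle carries no N–H to poison Pd/Cu, and the phthalimide tolerates Et3N.

**Step 2**
Reactants: 3
Product: 4, 4(5)-(3-aminoprop-1-yn-1-yl)-1H-imidazol-2-amine, isolated as the dihydrochloride
Conditions: N2H4·H2O (15 equiv), degassed EtOH, 80 °C, 2 h, then 120 °C (sealed tube or µw), 30 min; HCl/MeOH, filter off phthalhydrazide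
Reagents that add atoms: none (hydrazine delivers only H; the excised atoms leave as phthalhydrazide and pyrazole)
Why: Ing–Manske phthalimide hydrazinolysis combined with hydrazine-induced excision of C5–C7 of the imidazo[1,2-a]pyrimidine (ring opening, then pyrazole extrusion), a known way to release N-unsubstituted 2-aminoimidazoles. The alkyne sits on the donor C3 position, so it is not a Michael acceptor, and excluding O2 and Cu prevents diimide reduction of the alkyne.

**Step 3**
Reactants: 4 (as 2 HCl salt); 5, 2,2,2-trichloro-1-(4,5-dibromo-1H-pyrrol-2-yl)ethan-1-one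
Product: 6, N-[3-(2-amino-1H-imidazol-4(5)-yl)prop-2-yn-1-yl]-4,5-dibromo-1H-pyrrole-2-carboxamide, isolated as the halide-free free base
Conditions: i-Pr2NEt (3 equiv), DMF, 0 °C → rt; aq. NaHCO3 work-up; SiO2 (CH2Cl2/MeOH/NH3)
Reagents that add atoms: none (acyl donor 5 is a listed reactant; CHCl3 is lost)
Why: haloform-type amidation of a trichloromethyl ketone by the primary amine; the guanidine-like 2-aminoimidazole is a far poorer acyl acceptor. This is the same chemoselective acylation used to make oroidin-type amides, and mild base at rt avoids pyrrole N–H addition to the alkyne.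

**Step 4 (key step)**
Reactants: 6
Product: 7, stevensine, 4-(2-amino-1H-imidazol-4(5)-yl)-2,3-dibromo-6,7-dihydropyrrolo[2,3-c]azepin-8(1H)-one
Conditions: MeSO3H (neat, anhydrous, 0.02 M), Ar, 23 → 60 °C, 24–48 h; then cold aq. NH3 (or isolate as the mesylate salt)
Reagents that add atoms: none (isomerisation, C11H9Br2N5O → C11H9Br2N5O)
Why: Proposed new method: Markovnikov C-protonation of the alkyne at the CH2-side carbon gives a vinyl cation (2-aminodiazafulvene-allene cation) at the carbon bearing the π-donating 2-aminoimidazole; pyrrole C3, the only free pyrrole carbon, captures it by 7-endo-dig Friedel–Crafts alkenylation, and proton loss gives the ring-enforced cis C4=C5 olefin with no stereocentre created. In neat MeSO3H the amide oxygen is protonated and the pyrrole nitrogen is non-nucleophilic, which disfavours O- and N-cyclisation, and any adventitious hydration gives the aryl ketone, which can close to the same product by hydroxyalkylation and dehydration. The closest known reaction types are superacid-promoted intramolecular alkyne hydroarylation, Au-catalysed 7-endo-dig cyclisation of aryl-substituted N-propargyl pyrrole/indole-2-carboxamides to azepinones, and MeSO3H-mediated C3 closure of 4,5-dibromopyrrole-2-carboxamides onto tethered cations to form this same pyrrolo[2,3-c]azepin-8-one. The temperature is kept at or below 60 °C and halide is excluded to avoid acid/HBr-promoted protodebromination of the pyrrole.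

## Compound list

1 | 3-bromoimidazo[1,2-a]pyrimidine | Brc1cnc2ncccn12 | starting material
2 | N-propargylphthalimide | C#CCN1C(=O)c2ccccc2C1=O | starting material
3 | 2-[3-(imidazo[1,2-a]pyrimidin-3-yl)prop-2-yn-1-yl]isoindoline-1,3-dione | O=C1c2ccccc2C(=O)N1CC#Cc1cnc2ncccn12 | intermediate
4 | 4(5)-(3-aminoprop-1-yn-1-yl)-1H-imidazol-2-amine (used as 2 HCl salt) | NCC#Cc1cnc(N)[nH]1 | intermediate
5 | 2,2,2-trichloro-1-(4,5-dibromo-1H-pyrrol-2-yl)ethan-1-one | O=C(c1cc(Br)c(Br)[nH]1)C(Cl)(Cl)Cl | starting material
6 | N-[3-(2-amino-1H-imidazol-4(5)-yl)prop-2-yn-1-yl]-4,5-dibromo-1H-pyrrole-2-carboxamide | Nc1ncc(C#CCNC(=O)c2cc(Br)c(Br)[nH]2)[nH]1 | intermediate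
7 | stevensine | Nc1ncc(C2=CCNC(=O)c3[nH]c(Br)c(Br)c32)[nH]1 | target

## Summary

**Total steps:** 4
**Longest linear sequence:** 4 (1 + 2 → 3 → 4 → 6 → 7; 5 enters at step 3)

**Steps most likely to fail, with fallbacks**

1. **Step 4 (cycloisomerisation).** Risks are wrong-site protonation, O- or N-capture of the cation, slow ionisation of the cationic substrate, and debromination. Fallback: invert the bond-forming logic. Close the azepinone first from the 4,5-dibromopyrrole-2-carboxamide of 3-aminopropanal acetal in MeSO3H, trap the C4 cation with 2-aminoimidazole to give the 4,5-dihydro compound (hymenin), then install the C4=C5 olefin by imidazole bromination and acid-promoted HBr loss.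
2. **Step 2 (double hydrazinolysis).** Risks are sluggish cleavage of the neutral 3-alkynyl imidazopyrimidine, diimide reduction of the alkyne, and isolation of the very polar diamine. Fallback: introduce the 2-amino group by C–H functionalisation instead of unmasking. Couple 4-iodo-1-tritylimidazole with N-Boc-propargylamine (Sonogashira), lithiate C2 and azidate (n-BuLi, TsN3), reduce by Staudinger (PPh3/H2O, alkyne-safe), then remove Tr and Boc with acid to give 4.
3. **Step 1 (Sonogashira on an electron-rich, coordinating C3 bromide).** Risks are slow oxidative addition, Glaser dimerisation, and propargyl-to-allenyl isomerisation of 2. Fallback: reverse the coupling polarity with a Pd-catalysed direct C3–H alkynylation ("inverse Sonogashira") of parent imidazo[1,2-a]pyrimidine, using the 1-bromoalkyne made from 2 (NBS, cat. AgNO3).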